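**Plan**
Numbering: chromene O1, spiro C2 (= pinane C2), C3H2, isobutyl-bearing C4, C4a, C8a. Pinane C1–C7 has C6 as the CMe2 bridge, C7 as the CH2 bridge and C10 as the carbon on C2 (= chromene C3).
Enabling feature: in the six-membered ring of the pinane, spiro C2 stands 1,3 to C4, and chromene C3–C4 extend outward from C2. A temporary ketone at pinane C4 therefore makes C2 the β-carbon and chromene C4 the δ-carbon of a dienone.
Cuts: first the pinane C4 carbonyl is reinstated. Then O1–C2 and C4–C4a are cut together as two conjugate additions, giving syncarpic acid and a dienone. Last, the C3=C4 alkene of the dienone is cut to the verbenone methyl group and isovaleraldehyde.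
Forward: the pinane bicycle and the trione ring are bought. The 4-methylpentenyl chain is joined at C10, the trione is attached at C4, and the dihydropyran (the only ring made) closes in the same flask. The ketone is then deleted.
Stereochemistry: pinane C1 and C5 come from (1S)-(−)-verbenone. C2 and C4 are both set in the key step by attack on the dienone face opposite the gem-dimethyl bridge.

Key step: step 4

Assumption: (1S)-(−)-verbenone (enantiopure grade) and syncarpic acid are treated as purchasable compounds.

**Step 1**
Reactants: 1 (1S,5S)-(−)-verbenone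
Product: 2 linear TBS dienol ether of verbenone (exocyclic C2=C10 and ring C3=C4 double bonds, OTBS on C4, bridgeheads as in 1)
Conditions: TBSOTf (1.2 equiv), Et3N (2 equiv), CH2Cl2, 0 °C → rt
Reagents that add atoms: tert-butyldimethylsilyl triflate, CC(C)(C)[Si](C)(C)OS(=O)(=O)C(F)(F)F
Why: Soft enolisation (silyl dienol ether formation): O-silylation of the enone acidifies only the C10 methyl, because the α′ carbon is a bridgehead that cannot enolise (Bredt's rule), so a single linear dienol ether forms and no stereocentre is touched.

**Step 2**
Reactants: 2 TBS dienol ether of verbenone; 3 isovaleraldehyde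
Product: 4 (1S,5R)-4-(2-hydroxy-4-methylpentyl)-6,6-dimethylbicyclo[3.1.1]hept-3-en-2-one (both carbinol epimers)
Conditions: BF3·OEt2 (1.1 equiv), CH2Cl2, −78 °C; aq NaHCO3
Reagents that add atoms: none
Why: Vinylogous Mukaiyama aldol addition: the BF3-activated aldehyde is attacked by the unhindered terminal γ-carbon (C10) of the silyl dienol ether rather than by the ring α-carbon, the enone is restored, and the new carbinol centre, formed without control, is erased in step 3.

**Step 3**
Reactants: 4 δ-hydroxy enone
Product: 6 (1S,5R)-6,6-dimethyl-4-[(1E)-4-methylpent-1-enyl]bicyclo[3.1.1]hept-3-en-2-one, via mesylate 5 (not isolated)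
Conditions: MsCl, Et3N, CH2Cl2, 0 °C; then DBU, 0 °C → rt
Reagents that add atoms: none
Why: Mesylation followed by vinylogous E1cB elimination: DBU removes an acidic γ-proton at C10 and the extended enolate expels mesylate, which places the new double bond in conjugation and gives the E isomer because it avoids allylic strain between the chain and the ring.

**Step 4**
Reactants: 6 (E)-dienone; 7 syncarpic acid (1.5 equiv)
Product: 9 (1R,2S,4'S,5S)-4'-isobutyl-6,6,6',6',8',8'-hexamethyl-3',4'-dihydrospiro[bicyclo[3.1.1]heptane-2,2'-chromene]-4,5',7'(6'H,8'H)-trione (O1' anti to the CMe2 bridge and isobutyl cis to pinane C3), via open enol adduct 8 (not isolated)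
Conditions: DBU (20 mol %), PhMe (1 M), 80 °C; cold aq NaHCO3 wash
Reagents that add atoms: none
Why: The amidinium syncarpate ion pair adds through its central carbon (future C4a) to the δ-carbon of 6 in a 1,6-Michael addition, excess 7 protonates the extended dienolate, which settles as the conjugated enone 8, and the enol oxygen of 8 then adds to the β-carbon (pinane C2) in an intramolecular oxa-Michael addition. The closest known reaction type is the base- or amine-catalysed 1,6-addition/1,4-oxa-Michael cascade of cyclic 1,3-dicarbonyls and hydroxyarenes with 2,4-dienones and dienals, and oxa-Michael closure onto a fully substituted enone β-carbon is the ring-forming event of the Kabbe spirochromanone synthesis. The one ring that forms, the dihydropyran, closes 6-exo-trig, the C2=C3 bond of the pinene ring lying outside the new ring. Spiro C2 is controlled by the gem-dimethyl bridge, which blocks one face of the enone so that oxygen enters anti to it, the face that cuprates and alkaline peroxide use on verbenone. C4 is controlled by the same bridge, because carbon attack on the preferred s-trans E-dienone from the open face gives the 4S centre, and the 4R adduct would have to close with isobutyl 1,3-diaxial to bridgehead C1 instead of the C3 methylene, so it should lag behind as an acidic enol that the bicarbonate wash removes. The step needs δ- over β-attack, secured by the fully substituted, bridgehead-flanked β-carbon, C- over O-alkylation, secured by reversibility of the O-adduct, and a closed-ether equilibrium, helped by keeping the base catalytic and the solvent apolar so that the open form is never stored as its enolate salt.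

**Step 5**
Reactants: 9 spiro ketone
Product: 10 p-toluenesulfonylhydrazone of 9 at pinane C4 (C=N geometry of no consequence)
Conditions: TsNHNH2 (1.2 equiv), MeOH, 40 °C
Reagents that add atoms: p-toluenesulfonyl hydrazide, Cc1ccc(cc1)S(=O)(=O)NN
Why: Tosylhydrazone condensation under near-neutral conditions: only the pinane ketone reacts, since C7'=O lies between two quaternary carbons and C5'=O is a vinylogous ester carbonyl, and the absence of base keeps the β-oxygen substituent from being eliminated, so no stereocentre changes.

**Step 6**
Reactants: 10 tosylhydrazone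
Product: 13 (1R,2R,4'S,5S)-4'-isobutyl-6,6,6',6',8',8'-hexamethyl-3',4'-dihydrospiro[bicyclo[3.1.1]heptane-2,2'-chromene]-5',7'(6'H,8'H)-dione (CNP0231252.1), via N-boryl tosylhydrazine 11 (not isolated), via alkyl diazene 12 (not isolated)
Conditions: catecholborane (2 equiv), CHCl3, −10 → 0 °C; then NaOAc·3H2O, reflux
Reagents that add atoms: none
Why: Caglioti-type tosylhydrazone reduction in its catecholborane form: the borane hydroborates the C=N bond, acetate then triggers loss of sulfinate and the diazene loses nitrogen to leave CH2, all without strong acid or base, while the s-trans vinylogous ester and the doubly neopentyl ketone are inert to catecholborane and the four stereocentres are untouched.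

**Compound list**
1 | (1S,5S)-(−)-verbenone | CC1=CC(=O)[C@H]2C[C@@H]1C2(C)C | starting material
2 | tert-butyl[(6,6-dimethyl-4-methylidenebicyclo[3.1.1]hept-2-en-2-yl)oxy]dimethylsilane, bridgeheads as in 1 | C=C1C=C(O[Si](C)(C)C(C)(C)C)[C@H]2C[C@@H]1C2(C)C | intermediate
3 | isovaleraldehyde (3-methylbutanal) | CC(C)CC=O | starting material
4 | (1S,5R)-4-(2-hydroxy-4-methylpentyl)-6,6-dimethylbicyclo[3.1.1]hept-3-en-2-one, both carbinol epimers | CC(C)CC(O)CC1=CC(=O)[C@H]2C[C@@H]1C2(C)C | intermediate
5 | methanesulfonate of 4 | CC(C)CC(OS(C)(=O)=O)CC1=CC(=O)[C@H]2C[C@@H]1C2(C)C | intermediate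
6 | (1S,5R)-6,6-dimethyl-4-[(1E)-4-methylpent-1-enyl]bicyclo[3.1.1]hept-3-en-2-one | CC(C)C/C=C/C1=CC(=O)[C@H]2C[C@@H]1C2(C)C | intermediate
7 | syncarpic acid (2,2,4,4-tetramethylcyclohexane-1,3,5-trione) | CC1(C)C(=O)CC(=O)C(C)(C)C1=O | starting material
8 | open 1,6-adduct, enol form: (S)-carbon bearing isobutyl, the trione C-2 and the CH2 attached to the verbenone enone β-carbon | CC(C)C[C@@H](CC1=CC(=O)[C@H]2C[C@@H]1C2(C)C)C1=C(O)C(C)(C)C(=O)C(C)(C)C1=O | intermediate
9 | (1R,2S,4'S,5S)-spiro ketone (target skeleton with C=O at pinane C4) | CC(C)C[C@H]1C[C@@]2(CC(=O)[C@H]3C[C@@H]2C3(C)C)OC2=C1C(=O)C(C)(C)C(=O)C2(C)C | intermediate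
10 | tosylhydrazone of 9 at pinane C4 | CC(C)C[C@H]1C[C@@]2(CC(=NNS(=O)(=O)c3ccc(C)cc3)[C@H]3C[C@@H]2C3(C)C)OC2=C1C(=O)C(C)(C)C(=O)C2(C)C | intermediate
11 | N-(1,3,2-benzodioxaborol-2-yl) tosylhydrazine at pinane C4 (transient C4 configuration of no consequence) | CC(C)C[C@H]1C[C@@]2(CC(N(B3Oc4ccccc4O3)NS(=O)(=O)c3ccc(C)cc3)[C@H]3C[C@@H]2C3(C)C)OC2=C1C(=O)C(C)(C)C(=O)C2(C)C | intermediate
12 | monoalkyl diazene at pinane C4 | CC(C)C[C@H]1C[C@@]2(CC(N=N)[C@H]3C[C@@H]2C3(C)C)OC2=C1C(=O)C(C)(C)C(=O)C2(C)C | intermediate
13 | CNP0231252.1, (1R,2R,4'S,5S)-spiro[pinane-2,2'-chromene]-5',7'-dione | CC(C)C[C@H]1C[C@@]2(CC[C@H]3C[C@@H]2C3(C)C)OC2=C1C(=O)C(C)(C)C(=O)C2(C)C | target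

**Total step count:** 6. **Longest linear sequence:** 6 steps (1 → 2 → 4 → 6 → 9 → 10 → 13).

**Steps most likely to fail**

Step 4. Attack at an alkyl-substituted δ terminus may be sluggish. Facial discrimination at that remote carbon may be weak. The oxa-Michael equilibrium may also rest on the open side.
- The fallback sets out from 2 (together with 3 and 7) and comes back at 9.
- Knoevenagel condensation of 7 with 3 (cat. proline, CH2Cl2, MgSO4) gives 2-(3-methylbutylidene)-4,4,6,6-tetramethylcyclohexane-1,3,5-trione F1, which is used at once.
- Its inverse-electron-demand oxa-Diels–Alder reaction takes place across the exocyclic C2=C10 bond of 2. This diene is locked s-trans, so it can only act as an electron-rich 1,1-disubstituted alkene, the alkene class these alkylidene triones are known to add to.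
- The product is the spirocyclic silyl enol ether F2, with oxygen again anti to the bridge. The C4' epimers are separated.
- Acidic protodesilylation (aq HF, MeCN, 0 °C) never passes through a free enolate and releases 9.

Step 6. Nitrogen loss by way of a free radical at pinane C4 would permit β-scission of the strained C5–C6 bond. Hydroboration of the hindered C=N bond may also stall.
- The fallback sets out from 9, bypasses 10, and comes back at 13.
- Thioketalisation with ethane-1,2-dithiol and catalytic Zn(OTf)2 in CH2Cl2 at 0 °C gives the 1,3-dithiolane F3, which also shuts off β-elimination.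
- Mozingo desulfurisation with acetone-deactivated Raney nickel in EtOH then delivers 13.

Step 2. Competing attack through the ring α-carbon, protodesilylation back to the enone, or aldehyde self-condensation may erode the γ-aldol.
- The fallback sets out from 2 and comes back at 6, skipping 4 and 5.
- NBS in THF at 0 °C brominates the γ terminus to give 10-bromoverbenone F4.
- A Michaelis–Arbuzov reaction with triethyl phosphite gives the allylic phosphonate F5.
- Horner–Wadsworth–Emmons olefination of 3 (LiHMDS, THF, −78 → 0 °C) then forms the E-alkene of 6 directly.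

**Further compounds**
F1 | step 4 | 2-(3-methylbutylidene)-4,4,6,6-tetramethylcyclohexane-1,3,5-trione | CC(C)CC=C1C(=O)C(C)(C)C(=O)C(C)(C)C1=O
F2 | step 4 | TBS enol ether of 9 (pinane C3=C4, OTBS on C4) | CC(C)C[C@H]1C[C@@]2(C=C(O[Si](C)(C)C(C)(C)C)[C@H]3C[C@@H]2C3(C)C)OC2=C1C(=O)C(C)(C)C(=O)C2(C)C
F3 | step 6 | 1,3-dithiolane of 9 at pinane C4 | CC(C)C[C@H]1C[C@@]2(CC3(SCCS3)[C@H]3C[C@@H]2C3(C)C)OC2=C1C(=O)C(C)(C)C(=O)C2(C)C
F4 | step 2 | 10-bromoverbenone (4-bromomethyl-6,6-dimethylbicyclo[3.1.1]hept-3-en-2-one, bridgeheads as in 1) | BrCC1=CC(=O)[C@H]2C[C@@H]1C2(C)C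
F5 | step 2 | diethyl (verbenon-10-yl)phosphonate | CCOP(=O)(OCC)CC1=CC(=O)[C@H]2C[C@@H]1C2(C)C
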